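## Retrosynthetic overview
1. The last bond made is the ester C–O bond. It joins the primary C3–OH of the bicyclic diol to palmitic acid, which is built from C8, C6 and C2 pieces.
2. The C7 carbinol comes from methyl addition to a (Z)-cyclonon-2-enone.
3. The nine-membered ring comes from a three-carbon radical ring expansion of a 2,2-disubstituted cyclohexanone. A vinyl radical adds to C=O, the C7–C11 bond undergoes β-scission, and Bu3Sn• is lost. This creates the Z-enone and the exocyclic methylene together.
4. Quaternary C11 comes from Bu3SnLi addition and allylation of an α-methylene ketone. C4 and the tetrahydrofuran come from Felkin–Anh addition of an alkoxymethyllithium to a dienone, then Williamson closure on a CH2Cl group.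
5. The cyclohexene comes from a catalytic asymmetric Diels–Alder reaction of a 2-silyloxydiene with methyl vinyl ketone. Ring order: six-membered carbocycle, then tetrahydrofuran, then nine-membered ring.

Numbering used in the text (xenicane):
- C1 = ring OCH2
- C3 = exocyclic CH2O
- C4 = quaternary ether carbon
- C4a and C11a = ring-fusion CH
- C5–C11 = rest of the nine-membered ring (C7 carbinol, C8=C9, C11=C19H2)
- C12–C17 = dienyl chain
- C18 = methyl on C7

The target is (4R,4aS,7S,11aR).

Assumption: the (S)-proline-derived oxazaborolidinium salt is taken to give the (1R,2S) adduct of step 3. If the sense is opposite, its enantiomer is used and nothing else changes.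

## Route

Step 1
Reactants: 1 but-3-en-2-one (methyl vinyl ketone); 2 3-chloroprop-1-ene (allyl chloride)
Product: 3 (3E)-5-chloropent-3-en-2-one
Conditions: second-generation Hoveyda–Grubbs catalyst RuCl2(H2IMes)(=CH-C6H4-2-OiPr) (2 mol%), 2 (3 equiv), CH2Cl2, 40 °C
Reagents that add atoms: none
Why: Olefin cross-metathesis between an electron-poor enone and a simple terminal alkene is selective for the E cross product.

Step 2
Reactants: 3 (3E)-5-chloropent-3-en-2-one
Product: 4 tert-butyl{[(3E)-5-chloropenta-1,3-dien-2-yl]oxy}dimethylsilane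
Conditions: TBSOTf, Et3N, CH2Cl2, 0 °C
Reagents that add atoms: tert-butyldimethylsilyl triflate, CC(C)(C)[Si](C)(C)OS(=O)(=O)C(F)(F)F
Why: Soft enolisation (silyl triflate/amine) removes an α′-methyl proton and gives the cross-conjugated 2-silyloxydiene with the E alkene untouched.

Step 3
Reactants: 4 tert-butyl{[(3E)-5-chloropenta-1,3-dien-2-yl]oxy}dimethylsilane; 1 but-3-en-2-one
Product: 5 1-[(1R,2S)-4-{[tert-butyl(dimethyl)silyl]oxy}-2-(chloromethyl)cyclohex-3-en-1-yl]ethan-1-one (cis)
Conditions: (S)-B-(o-tolyl)oxazaborolidine from (S)-α,α-diphenylprolinol, activated with Tf2NH (10 mol%), CH2Cl2, −78 to −40 °C; chromatography removes the minor trans (exo) adduct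
Reagents that add atoms: none
Why: Cationic oxazaborolidine-catalysed asymmetric Diels–Alder reaction: the silyloxy and alkyl groups of the diene both direct its CH2 terminus to the β-carbon of the enone, the endo transition state gives the cis adduct and the catalyst fixes the future C11a; the exo adduct is removed because the epimerisation in step 4 would carry it into the enantiomeric series.

Step 4
Reactants: 5 cis acetylcyclohexene; 6 3-methylbut-2-enal (prenal)
Product: 9 (2E)-1-[(1S,2S)-4-{[tert-butyl(dimethyl)silyl]oxy}-2-(chloromethyl)cyclohex-3-en-1-yl]-5-methylhexa-2,4-dien-1-one (trans), via aldol acetate 7 (not isolated), via cis-dienone 8 (not isolated)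
Conditions: LDA (1.05 equiv), THF, −78 °C; 6; Ac2O (1.2 equiv), −78 to 0 °C; DBU (3 equiv), rt, 12 h
Reagents that add atoms: none
Why: Kinetic aldol addition at the methyl group, acetylation and E1cB elimination give the E-dienone, and DBU equilibrates the acidic C4a–H so that cis-8 passes to the diequatorial trans-9, which sets C4a relative to C11a; chloride is used because it is too poor a leaving group for cyclopropane formation under these conditions.

Step 5
Reactants: 9 trans-dienone
Product: 11 (1R,3aS,7aS)-5-{[tert-butyl(dimethyl)silyl]oxy}-1-{[(4-methoxybenzyl)oxy]methyl}-1-[(1E)-4-methylpenta-1,3-dien-1-yl]-1,3,3a,6,7,7a-hexahydro-2-benzofuran (trans-fused), via lithium chloro-alkoxide 10 (not isolated)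
Conditions: PMBOCH2SnBu3 (1.3 equiv), n-BuLi (1.25 equiv), THF, −78 °C; 9, −78 °C; then DMPU, NaI (0.1 equiv), −78 to 45 °C
Reagents that add atoms: tributyl{[(4-methoxybenzyl)oxy]methyl}stannane, CCCC[Sn](CCCC)(CCCC)COCc1ccc(OC)cc1
Why: α-Alkoxyorganolithium 1,2-addition under Felkin–Anh control followed by intramolecular Williamson etherification: with the branched C11a carbon anti to the nucleophile and H-4a next to the dienyl arm, PMBOCH2Li attacks the Si face of the ketone and sets (4R), the carbonyl oxygen is kept as the ring oxygen, and 5-exo-tet displacement of chloride closes the trans-fused tetrahydrofuran without touching a stereocentre.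

Step 6
Reactants: 11 silyl enol ether
Product: 14 (1R,3aR,7aS)-1-{[(4-methoxybenzyl)oxy]methyl}-4-methylidene-1-[(1E)-4-methylpenta-1,3-dien-1-yl]hexahydro-2-benzofuran-5(3H)-one, via Mannich base 12 (not isolated), via methiodide 13 (not isolated)
Conditions: CH2=NMe2+ I− (1.5 equiv), CH2Cl2, rt; aq NaHCO3 wash; MeI, Et2O, rt; sat. aq NaHCO3–CH2Cl2, rt; used at once
Reagents that add atoms: Eschenmoser's salt, C=[N+](C)C.[I-]
Why: Mannich reaction of the regiodefined silyl enol ether with Eschenmoser's salt, then Hofmann-type elimination of the methiodide, places the methylene only at the future C11; the weak base avoids migration of the double bond into the ring fusion.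

Step 7
Reactants: 14 α-methylene ketone; 15 1,3-dibromoprop-1-ene (commercial cis/trans mixture)
Product: 17 (1R,3aR,7aS)-4-(3-bromoprop-2-en-1-yl)-1-{[(4-methoxybenzyl)oxy]methyl}-1-[(1E)-4-methylpenta-1,3-dien-1-yl]-4-[(tributylstannyl)methyl]hexahydro-2-benzofuran-5(3H)-one (C4 epimers and E/Z mixture used as such), via stannyl lithium enolate 16 (not isolated)
Conditions: Bu3SnH, LDA, THF, 0 °C; 14, −78 °C; 15 (2 equiv), DMPU, −78 to −30 °C
Reagents that add atoms: tributyltin hydride, CCCC[SnH](CCCC)CCCC
Why: Stannyl anion conjugate addition gives the enolate regiospecifically at the future C11, and allylic SN2 alkylation builds the quaternary carbon; its configuration and the bromide geometry do not matter because both are erased in step 8.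

Step 8
Reactants: 17 bromoallyl stannylmethyl cyclohexanone
Product: 20 (4R,4aS,11aR)-3-[(4-methoxybenzyl)oxy]-18-nor-1,4-epoxyxenica-8Z,11(19),12E,14-tetraen-7-one (trans-fused tetrahydrofuran on a nine-membered ring that holds a Z-enone and an exocyclic methylene), via bicyclic alkoxyl radical 18 (not isolated), via ring-expanded tertiary radical 19 (not isolated)
Conditions: Bu3SnH (0.1 equiv) and AIBN (0.1 equiv) by syringe pump, PhH (0.01 M), 80 °C
Reagents that add atoms: none
Why: Proposed new method: Bu3Sn• abstracts bromine from either vinyl bromide isomer, the rapidly inverting σ-vinyl radical adds 5-exo to the neighbouring C7 ketone carbon to give alkoxyl radical 18, β-scission of the fully substituted C7–C11 bond gives the β-stannyl tertiary radical 19, and loss of Bu3Sn• creates the C11=C19 methylene and carries the chain, so the ring grows from six to nine atoms, the five-membered transition structure fixes C8=C9 as Z, and neither a stoichiometric hydride donor nor a base that could conjugate the skipped dienone is present; the closest known reaction types are the Dowd–Beckwith three-carbon ring expansion of haloalkyl β-keto esters and the fragmentation of β-stannyl radicals, which have not been combined with a vinyl radical on an unactivated ketone.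

Step 9
Reactants: 20 nine-membered enone
Product: 21 (4R,4aS,7S,11aR)-3-[(4-methoxybenzyl)oxy]-1,4-epoxyxenica-8Z,11(19),12E,14-tetraen-7-ol
Conditions: MeLi (3 equiv), anhydrous CeCl3 (3.2 equiv), THF, −78 °C; aq NH4Cl
Reagents that add atoms: methyllithium, [Li]C
Why: Organocerium 1,2-addition: the non-basic reagent avoids γ-deprotonation at C10 and conjugate addition, the carbonyl of the medium-ring Z-enone stands roughly perpendicular to the mean ring plane so that only its outer face is open, and in the conformer expected for the trans-fused bicycle the oxygen points to the side of H-4a, so methyl enters the Re face and gives (7S).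

Step 10
Reactants: 21 PMB ether
Product: 22 (4R,4aS,7S,11aR)-1,4-epoxyxenica-8Z,11(19),12E,14-tetraene-3,7-diol
Conditions: DDQ (1.3 equiv), CH2Cl2–pH 7 phosphate buffer (10:1), 0 °C
Reagents that add atoms: none
Why: Oxidative cleavage of the p-methoxybenzyl ether under buffered neutral conditions spares the acid-labile tertiary allylic alcohol and dienyl ether and touches no stereocentre.

Step 11
Reactants: 23 oct-1-ene; 24 1,6-dibromohexane
Product: 26 1-bromotetradecane, via B-octyl-9-BBN 25 (not isolated)
Conditions: 9-BBN-H, THF, rt; then 24 (4 equiv), Pd(OAc)2 (4 mol%), PCy3 (8 mol%), K3PO4·H2O (1.2 equiv), THF, rt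
Reagents that add atoms: none
Why: Anti-Markovnikov hydroboration followed by alkyl–alkyl Suzuki–Miyaura coupling; the excess of dibromide restricts coupling to one end.

Step 12
Reactants: 26 1-bromotetradecane; 27 acetic acid
Product: 29 hexadecanoic acid (palmitic acid), via dilithium acetate dianion 28 (not isolated)
Conditions: 27, LDA (2.1 equiv), THF–DMPU, 0 to 40 °C; 26, rt; aq HCl
Reagents that add atoms: none
Why: Alkylation of a carboxylic acid dianion with a primary bromide (SN2) adds the last two carbons and delivers the free acid directly.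

Step 13
Reactants: 22 diol; 29 hexadecanoic acid
Product: 31 (4R,4aS,7S,11aR)-7-hydroxy-1,4-epoxyxenica-8Z,11(19),12E,14-tetraen-3-yl hexadecanoate (target CNP0150666.1), via O-acylisourea 30 (not isolated)
Conditions: DCC (1.2 equiv), DMAP (0.2 equiv), CH2Cl2, 0 °C to rt
Reagents that add atoms: none
Why: Steglich esterification acylates only the primary C3–OH, because the tertiary C7–OH is inert under these conditions.

## Compound list
1 | but-3-en-2-one | CC(=O)C=C | starting material
2 | 3-chloroprop-1-ene | C=CCCl | starting material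
3 | (3E)-5-chloropent-3-en-2-one | CC(=O)/C=C/CCl | intermediate
4 | tert-butyl{[(3E)-5-chloropenta-1,3-dien-2-yl]oxy}dimethylsilane | C=C(O[Si](C)(C)C(C)(C)C)/C=C/CCl | intermediate
5 | cis Diels–Alder adduct (1R,2S) | C1=C(O[Si](C)(C)C(C)(C)C)CC[C@@H](C(C)=O)[C@H]1CCl | intermediate
6 | 3-methylbut-2-enal | CC(C)=CC=O | starting material
7 | aldol acetate (carbinol epimers) | C1=C(O[Si](C)(C)C(C)(C)C)CC[C@@H](C(=O)CC(OC(C)=O)C=C(C)C)[C@H]1CCl | intermediate (not isolated)
8 | cis-dienone (1R,2S) | C1=C(O[Si](C)(C)C(C)(C)C)CC[C@@H](C(=O)/C=C/C=C(C)C)[C@H]1CCl | intermediate (not isolated)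
9 | trans-dienone (1S,2S) | C1=C(O[Si](C)(C)C(C)(C)C)CC[C@H](C(=O)/C=C/C=C(C)C)[C@H]1CCl | intermediate
10 | lithium chloro-alkoxide, (R) at the new carbinol carbon | C1=C(O[Si](C)(C)C(C)(C)C)CC[C@H]([C@](O[Li])(/C=C/C=C(C)C)COCc3ccc(OC)cc3)[C@H]1CCl | intermediate (not isolated)
11 | trans-fused tetrahydrofuran silyl enol ether (1R,3aS,7aS) | C1=C(O[Si](C)(C)C(C)(C)C)CC[C@H]2[C@H]1CO[C@@]2(/C=C/C=C(C)C)COCc3ccc(OC)cc3 | intermediate
12 | Mannich base (epimers at the aminomethyl carbon) | CN(C)CC1C(=O)CC[C@H]2[C@H]1CO[C@@]2(/C=C/C=C(C)C)COCc3ccc(OC)cc3 | intermediate (not isolated)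
13 | methiodide of 12 | C[N+](C)(C)CC1C(=O)CC[C@H]2[C@H]1CO[C@@]2(/C=C/C=C(C)C)COCc3ccc(OC)cc3.[I-] | intermediate (not isolated)
14 | α-methylene ketone (1R,3aR,7aS) | C=C1C(=O)CC[C@H]2[C@H]1CO[C@@]2(/C=C/C=C(C)C)COCc3ccc(OC)cc3 | intermediate
15 | 1,3-dibromoprop-1-ene (cis/trans) | BrCC=CBr | starting material
16 | stannyl lithium enolate | CCCC[Sn](CCCC)(CCCC)CC1=C(O[Li])CC[C@H]2[C@H]1CO[C@@]2(/C=C/C=C(C)C)COCc3ccc(OC)cc3 | intermediate (not isolated)
17 | bromoallyl stannylmethyl cyclohexanone (quaternary carbon and C=C unspecified) | CCCC[Sn](CCCC)(CCCC)CC1(CC=CBr)C(=O)CC[C@H]2[C@H]1CO[C@@]2(/C=C/C=C(C)C)COCc3ccc(OC)cc3 | intermediate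
18 | bicyclic alkoxyl radical | CCCC[Sn](CCCC)(CCCC)CC14CC=CC4([O])CC[C@H]2[C@H]1CO[C@@]2(/C=C/C=C(C)C)COCc3ccc(OC)cc3 | intermediate (not isolated)
19 | ring-expanded tertiary radical | CCCC[Sn](CCCC)(CCCC)C[C]1C/C=C\C(=O)CC[C@H]2[C@H]1CO[C@@]2(/C=C/C=C(C)C)COCc3ccc(OC)cc3 | intermediate (not isolated)
20 | nine-membered Z-enone (4R,4aS,11aR) | C=C1C/C=C\C(=O)CC[C@H]2[C@H]1CO[C@@]2(/C=C/C=C(C)C)COCc3ccc(OC)cc3 | intermediate
21 | tertiary alcohol PMB ether (4R,4aS,7S,11aR) | C=C1C/C=C\[C@@](C)(O)CC[C@H]2[C@H]1CO[C@@]2(/C=C/C=C(C)C)COCc3ccc(OC)cc3 | intermediate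
22 | diol (4R,4aS,7S,11aR) | C=C1C/C=C\[C@@](C)(O)CC[C@H]2[C@H]1CO[C@@]2(/C=C/C=C(C)C)CO | intermediate
23 | oct-1-ene | C=CCCCCCC | starting material
24 | 1,6-dibromohexane | BrCCCCCCBr | starting material
25 | B-octyl-9-borabicyclo[3.3.1]nonane | CCCCCCCCB1C2CCCC1CCC2 | intermediate (not isolated)
26 | 1-bromotetradecane | CCCCCCCCCCCCCCBr | intermediate
27 | acetic acid | CC(=O)O | starting material
28 | dilithium acetate dianion | [Li]CC(=O)O[Li] | intermediate (not isolated)
29 | hexadecanoic acid | CCCCCCCCCCCCCCCC(=O)O | intermediate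
30 | O-palmitoyl-N,N′-dicyclohexylisourea | CCCCCCCCCCCCCCCC(=O)OC(=NC1CCCCC1)NC1CCCCC1 | intermediate (not isolated)
31 | CNP0150666.1 | C=C1C/C=C\[C@@](C)(O)CC[C@H]2[C@H]1CO[C@@]2(/C=C/C=C(C)C)COC(=O)CCCCCCCCCCCCCCC | target

## Step count and risks
Total steps: 13. Longest linear sequence: 11 (steps 1–10 and 13). Steps 11–12 form a side branch.

**Risk 1: step 8, the new ring expansion.**
- The vinyl radical may undergo 1,5-hydrogen transfer from C11a–H or SnCH2 faster than it adds to the ketone.
- Bromine abstraction may be too slow to sustain the chain.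
- Stannyl radicals may add to the diene.

The fallback uses known chemistry, sets out from 14 and returns at 20. Commercial ethyl (Z)-3-iodoacrylate is reduced with DIBAL-H to (Z)-3-iodoprop-2-en-1-ol F1. This is brominated (CBr4, PPh3) to (Z)-3-bromo-1-iodoprop-1-ene F2. Bu3SnLi addition to 14 and trapping with F2 gives the Z-iodoallyl stannylmethyl ketone F3. Treatment with n-BuLi in THF at −78 °C triggers iodine–lithium exchange and intramolecular 1,2-addition, which gives the cis-fused γ-hydroxystannane F4. Pb(OAc)4 with CaCO3 in benzene then effects the established oxidative 1,4-fragmentation of a γ-hydroxystannane. This step is also a ring expansion, and it cleaves C7–C11 to give 20.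

**Risk 2: step 9.**
The face of the medium-ring ketone that is attacked rests only on a conformational argument. The 7-epimer could dominate, and C10 deprotonation is possible.

The fallback sets out from 20 and returns at 21. It replaces substrate control by catalyst control. The reagents are Me2Zn and Ti(OiPr)4 with 10 mol% of the trans-1,2-bis(hydroxycamphorsulfonamido)cyclohexane ligand in toluene at rt. The ligand antipode that reinforces or overrides the ring bias is chosen, and the epimers are separated at 21. This path makes no new compound F0.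

**Risk 3: step 5.**
- The basic organolithium may enolise the dienone or add in a conjugate sense.
- The Felkin–Anh ratio may be modest.
- The lithium alkoxide may close slowly.

The fallback sets out from 9 and returns at 11. Dimethylsulfonium methylide (Me3S+ I−, KHMDS, THF, −20 °C) is softer and less basic, and transfers CH2 to the same ketone face to give the chloro dienyl epoxide F5. Sodium 4-methoxybenzyl alkoxide (PMBOH, NaH, DMF) then opens the epoxide at its CH2 terminus with retention at C4. The tertiary alkoxide so released closes onto CH2Cl to give 11.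

## Further compounds
F1 | step 8 | (Z)-3-iodoprop-2-en-1-ol | OC/C=C\I
F2 | step 8 | (Z)-3-bromo-1-iodoprop-1-ene | BrC/C=C\I
F3 | step 8 | Z-iodoallyl stannylmethyl ketone (quaternary carbon unspecified) | CCCC[Sn](CCCC)(CCCC)CC1(C/C=C\I)C(=O)CC[C@H]2[C@H]1CO[C@@]2(/C=C/C=C(C)C)COCc3ccc(OC)cc3
F4 | step 8 | cis-fused γ-hydroxystannane (hydrindenol) | CCCC[Sn](CCCC)(CCCC)CC14CC=CC4(O)CC[C@H]2[C@H]1CO[C@@]2(/C=C/C=C(C)C)COCc3ccc(OC)cc3
F0 | step 9 | none | none
F5 | step 5 | chloro dienyl epoxide | C1=C(O[Si](C)(C)C(C)(C)C)CC[C@H]([C@]3(/C=C/C=C(C)C)CO3)[C@H]1CCl
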